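1. The ratio of right-handed to left-handed product converts into the share asked for: the share is 1 over 1 plus that ratio.

| flask | left-handed substrate | right-handed substrate | partner | protic impurity | temperature | remark | time |
|---|---|---|---|---|---|---|---|
| alder | 5 mM | 5 mM | 4 mM | 1 mM | 95 °C | run made earlier |  |
| birch | 5 mM | 5 mM | 4 mM | 2.2 mM | 106 °C | run made earlier |  |
| cedar | 5 mM | 5 mM | 8 mM | 1.5 mM | 95 °C | run made earlier |  |
| delta | 5.0 mM | 5.0 mM | 4.00 mM | 1.50 mM | 110 °C |  | 2.0 min |
| epsilon | 5.0 mM | 5.0 mM | 4.00 mM | 1.50 mM | 90 °C |  | 2.0 min |

alder run (percent of the left-handed substrate and right-handed substrate together charged)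

| time / min | left-handed product / % | right-handed product / % | left-handed substrate / % |
|---|---|---|---|
| 0.333 | 4.1 | 0.8 | 45.0 |
| 0.667 | 9.1 | 0.5 | 41.8 |
| 1.00 | 10.0 | 0.3 | 40.1 |
| 2.00 | 14.2 | 2.3 | 35.3 |
| 3.00 | 15.9 | 1.4 | 33.5 |

birch run (percent of the left-handed substrate and right-handed substrate together charged)

| time / s | left-handed product / % | right-handed product / % | left-handed substrate / % |
|---|---|---|---|
| 10.0 | 4.2 | 0 | 46.1 |
| 20.0 | 7.7 | 0.1 | 41.1 |
| 30.0 | 6.7 | 1.3 | 39.8 |
| 50.0 | 10.8 | 0.4 | 40.0 |
| 80.0 | 11.3 | 1.7 | 38.7 |
| 90.0 | 11.0 | 1.1 | 40.2 |

cedar run (percent of the left-handed substrate and right-handed substrate together charged)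

| time / min | left-handed product / % | right-handed product / % | left-handed substrate / % |
|---|---|---|---|
| 0.667 | 14.8 | 1.8 | 35.5 |
| 1.33 | 21.7 | 0.6 | 29.8 |
| 2.00 | 22.2 | 1.0 | 26.8 |
| 3.00 | 26.1 | 1.4 | 23.9 |

(readings scatter by 1 percentage point)

* the best flask by share of left-handed product in all that became left-handed product or right-handed product; "all alike" if 1.5 percentage points covers them all (delta / epsilon / all alike)
* share of left-handed product in all that became left-handed product or right-handed product, delta
* share of left-handed product in all that became left-handed product or right-handed product, epsilon

- partner is single-handed; left-handed substrate and right-handed substrate are mirror images of each other, charged as a racemate, each of them at the stated concentration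
- steps that have been proposed: partner + left-handed substrate -> left-handed product; partner + right-handed substrate -> right-handed product; 2 partner -> homo dimer; partner + protic impurity -> quenched reagent
- the handed part of partner does not stay in what it makes, so the products of the two hands are mirror images too

2. Partner and protic impurity: if both product steps run as partner times substrate, they draw on the same partner at each moment, so partner cancels from the ratio. These charges then move how far a flask gets, and the share through that.

3. Time enters through the substrates. Readings of left-handed substrate in these runs stretch from 46.1 % (birch, first reading) to 23.9 % (cedar, last reading), so a ratio pooled over these runs averages across that range.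

4. Temperature: alder and cedar at 95 °C give 0.0731, and birch at 106 °C gives 0.0890. That gap is smaller than birch's own scatter of 0.0474, so these readings resolve no temperature trend.

5. The number itself: right-handed readings sum to 14.7 % and left-handed readings to 190 %, giving 0.0774, the pooled handed ratio, summed right-handed over summed left-handed readings. Its inverse, 12.9, is an apparent selectivity factor. The share is 92.8 %, and the scatter moves it by 1.8 percentage points, more than the margin. With no trend resolved, and with that uncertainty on it, this reckoning commits to that one share for delta and epsilon: all alike.

The forecast gave 91.5 % for delta and 94.3 % for epsilon and chose epsilon, differing from this reckoning in holding that the preference “should weaken as temperature rises”.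

The flasks give 92.7 % in delta and 92.8 % in epsilon: all alike.

    partner + left-handed substrate → left-handed product (k = 4.20 /M/s, Ea = 58.0 kJ/mol)
    partner + right-handed substrate → right-handed product (k = 0.280 /M/s, Ea = 56.0 kJ/mol)
    2 partner → homo dimer (k = 2.90 /M/s, Ea = 59.0 kJ/mol)
    partner + protic impurity → quenched reagent (k = 35.0 /M/s, Ea = 54.0 kJ/mol)
    (constants at 110 °C)

At the start of delta, partner goes into left-handed product at 0.40 of its rate into quenched reagent, so the step to left-handed product is the slower of these two. At 2.00 min, delta keeps 3.0 % of its partner and 69 % of its left-handed substrate. The pooled handed ratio turns delta's 15.4 % of left-handed product into 1.19 % of right-handed product, and delta holds 1.21 %. In a neighbour flask, delta with 3.8 mM of protic impurity, the same ratio turns 7.54 % of left-handed product into 0.584 %, and that flask holds 0.542 %.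

Readings and results stem from a simulated flask on assumed constants; noise was put on by code.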